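**Retrosynthetic overview**
1. The only ring, the 25-membered lactone, is opened at the acyl C–O bond: 3 ⇒ 24-hydroxytetracosanoic acid 2. It is closed by a serine hydrolase (lipase), the laboratory counterpart of the natural acyl-transfer lactonization.
2. 2 ⇒ tetracosanoic acid 1 by disconnecting the terminal C24–O bond, i.e. a P450 ω-hydroxylation of the intact C24 fatty acid, as in the presumed pathway (ω-oxidation, then lactonization).
3. No C–C bond is formed and no protecting group is used; the whole carbon chain is bought.
4. Ring order: one ring, formed in the last step.

Assumption: the target has no stereocentre and is achiral, so "single enantiomer" needs no stereocontrol.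
Assumption: enzymes and cofactors are catalysts; enzyme-bound species (iron-oxo Compound I, acyl-enzyme) are not discrete compounds and carry no number.

**Step 1**
Reactants: 1 tetracosanoic acid (lignoceric acid)
Product: 2 24-hydroxytetracosanoic acid
Conditions: CYP4F2/CPR membrane fraction (recombinant, P. pastoris), NADP+ (cat.), GDH, D-glucose (1.5 equiv), air (O2), catalase, α-cyclodextrin, KPi buffer pH 7.4, 30 °C; stop at partial conversion, recover 1
Reagents that add atoms: dioxygen, O=O
Why: Proposed new method: preparative use of a very-long-chain fatty acid ω-hydroxylase (cytochrome P450 ω-hydroxylation), in which the narrow substrate channel holds the carboxylate at its mouth and lets only the C24 methyl group reach the iron-oxo species, which abstracts a hydrogen atom and returns OH by oxygen rebound to give the primary alcohol without touching the 22 methylene groups; the closest known reactions are the analytical-scale ω-hydroxylation of C22–C26 saturated fatty acids by CYP4F enzymes and the gram-scale CYP52/CYP153A ω-hydroxylation of C12–C18 fatty acids, and no stereocentre is formed.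

**Step 2**
Reactants: 2 24-hydroxytetracosanoic acid
Product: 3 24-tetracosanolide (oxacyclopentacosan-2-one)
Conditions: Novozym 435 (immobilised CALB), 4 Å MS, toluene, 2 mM (2 added in portions over 24 h), 75 °C, 48 h
Reagents that add atoms: none
Why: Lipase-catalysed macrolactonization (serine-hydrolase acyl transfer): the active-site serine is acylated by the free acid and the acyl-enzyme is captured intramolecularly by the ω-hydroxyl, the sieves take up the water that is the only co-product, and at 2 mM the reversible ring–chain equilibrium favours the strain-free 25-membered monolactone over diolide and linear oligoesters; no stereocentre is formed.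

**Compound list**
1 | tetracosanoic acid (lignoceric acid) | CCCCCCCCCCCCCCCCCCCCCCCC(=O)O | starting material
2 | 24-hydroxytetracosanoic acid | OCCCCCCCCCCCCCCCCCCCCCCCC(=O)O | intermediate
3 | 24-tetracosanolide (oxacyclopentacosan-2-one) | O=C1CCCCCCCCCCCCCCCCCCCCCCCO1 | target

**Total step count:** 2
**Longest linear sequence:** 2

**Steps most likely to fail**
The route has only two steps, so both are ranked and there is no third.

1. Step 1 (highest risk). The acid is almost insoluble in water, turnover numbers of the P450 are limited, and over-oxidation to the 1,24-diacid is possible. Fallback: give up the C–H oxidation and build 2 by a protecting-group-free C12 + C12 alkyl–alkyl coupling. This fallback does not use 1; it sets out from two other cheap commercial compounds and comes back to the route at 2. 12-Bromododecan-1-ol F1 is deprotonated with MeMgCl (1.0 equiv, THF, −20 °C) to chloromagnesium 12-bromododecan-1-olate F2. Activated Mg turnings in refluxing THF convert F2 into the alkoxide Grignard (Normant-type) reagent chloromagnesium 12-(bromomagnesio)dodecan-1-olate F3. Separately, 12-bromododecanoic acid F4 is deprotonated with MeMgCl (1.0 equiv, THF, −20 °C) to chloromagnesium 12-bromododecanoate F5. F3 (1.3 equiv) is added to F5 with Li2CuCl4 (2 mol%) in THF/NMP at −10 °C to rt (Kochi-type copper-catalysed sp3–sp3 coupling; the carboxylate salt is inert to the Grignard reagent). This gives the bis(chloromagnesium) salt of 24-hydroxytetracosanoic acid F6, and 1 M HCl work-up with crystallisation gives 2.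

2. Step 2. The hydroxy acid is poorly soluble, and diolide or linear oligoesters may dominate if the effective concentration is too high or the enzyme handles the C24 chain poorly. Fallback: replace the enzyme by a stoichiometric thioester activation of the same acyl C–O closure. It sets out from 2 and comes back to the route at 3. 2 is treated with 2,2'-dipyridyl disulfide and PPh3 (1.5 equiv each, THF/toluene, rt) to give S-(pyridin-2-yl) 24-hydroxytetracosanethioate F7. Its solution is added by syringe pump to refluxing xylene (final 1 mM, AgOTf optional). Proton transfer from the hydroxyl to the pyridine nitrogen activates both ends (Corey–Nicolaou double activation) and the ring closes to 3.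

**Further compounds**
F1 | step 1 | 12-bromododecan-1-ol | OCCCCCCCCCCCCBr
F2 | step 1 | chloromagnesium 12-bromododecan-1-olate | Cl[Mg]OCCCCCCCCCCCCBr
F3 | step 1 | chloromagnesium 12-(bromomagnesio)dodecan-1-olate | Cl[Mg]OCCCCCCCCCCCC[Mg]Br
F4 | step 1 | 12-bromododecanoic acid | OC(=O)CCCCCCCCCCCBr
F5 | step 1 | chloromagnesium 12-bromododecanoate | Cl[Mg]OC(=O)CCCCCCCCCCCBr
F6 | step 1 | bis(chloromagnesium) salt of 24-hydroxytetracosanoic acid | Cl[Mg]OCCCCCCCCCCCCCCCCCCCCCCCC(=O)O[Mg]Cl
F7 | step 2 | S-(pyridin-2-yl) 24-hydroxytetracosanethioate | OCCCCCCCCCCCCCCCCCCCCCCCC(=O)Sc1ccccn1
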